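**Retrosynthetic overview**
- The target comes from a silyl-protected hydroxy methylene-lactone by O5 acylation and desilylation. The γ-lactone is the second ring formed: a C12 amide opens the β-epoxide of a cycloheptene at C6, which sets C5 and C6 and the cis ring fusion.
- The seven-membered carbocycle is the first ring formed, by ring-closing metathesis (C5=C6) of an acyclic triene with vinyl groups on C1 and C7.
- The triene comes from chelation-controlled vinyl addition to a C1 ketone (sets C1), followed by dithiane unmasking at C2 and release of the C11 methylene from a Mannich base.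
- The C9–C10 bond comes from a syn boron aldol joining fragment A (C6–C9, C11–C13; C7 set by asymmetric conjugate vinylation of 5,6-dihydro-2H-pyran-2-one) with fragment B (C1–C4, C10, C14, C15; from 1,3-dithiane, (R)-propylene oxide and propanal).
- The ester side chain comes from (S)-2-methylbutan-1-ol via the acid and its anhydride.

Assumption (locants used below): C1 quaternary carbinol; C2–C4, C15 the 3-hydroxybutanoyl chain; C5 acyloxy CH; C6 lactone O–CH; C7 ring-fusion CH; C8 CH2; C9 CHOH; C10/C14 CHMe; C11–C13 methylene lactone. The target is 1S,4R,5S,6R,7S,9R,10S with a (2S)-2-methylbutanoate on O5.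

**Fragment A**

Step 1
Reactants: 1 5,6-dihydro-2H-pyran-2-one
Product: 2 (4S)-4-ethenyloxan-2-one
Conditions: CH2=CHBF3K, [Rh(cod)2]PF6 (3 mol %), (S)-BINAP, toluene/H2O, 100 °C
Reagents that add atoms: potassium vinyltrifluoroborate, C=C[B-](F)(F)F.[K+]
Why: Rhodium-catalysed asymmetric 1,4-addition (Hayashi–Miyaura type); the (S)-BINAP complex delivers the vinyl group to one face of the unsaturated lactone and sets C7.

Step 2
Reactants: 2 (4S)-4-ethenyloxan-2-one
Product: 4 (3S,4R)-3-[(dimethylamino)methyl]-4-ethenyloxan-2-one, via lithium enolate 3 (not isolated)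
Conditions: LiN(iPr)2, THF, –78 °C; CH2=NMe2+ I–, –78 °C to rt
Reagents that add atoms: Eschenmoser's salt, C=[N+](C)C.[I-]
Why: Mannich aminomethylation of the lactone enolate trans to the C7 vinyl group; the CH2NMe2 group is the masked C13 methylene and the C11 centre is erased later.

Step 3
Reactants: 4 (3S,4R)-3-[(dimethylamino)methyl]-4-ethenyloxan-2-one
Product: 5 (2S,3R)-2-[(dimethylamino)methyl]-3-ethenyl-5-hydroxy-N,N-dimethylpentanamide
Conditions: Me2NH (2 M in THF, excess), 45 °C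
Reagents that add atoms: dimethylamine, CNC
Why: Aminolysis of the δ-lactone gives a tertiary amide that survives the later Grignard step and later acts as the internal nucleophile for lactonisation.

Step 4
Reactants: 5 (2S,3R)-2-[(dimethylamino)methyl]-3-ethenyl-5-hydroxy-N,N-dimethylpentanamide
Product: 6 (2S,3R)-2-[(dimethylamino)methyl]-3-ethenyl-N,N-dimethyl-5-oxopentanamide
Conditions: SO3·pyridine, DMSO, iPr2NEt, CH2Cl2, 0 °C
Reagents that add atoms: none
Why: Parikh–Doering oxidation stops at the aldehyde (C9) and tolerates the tertiary amine; no stereocentre is touched.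

**Fragment B**

Step 5
Reactants: 7 1,3-dithiane; 8 (2R)-2-methyloxirane
Product: 10 (2R)-1-(1,3-dithian-2-yl)propan-2-ol, via 2-lithio-1,3-dithiane 9 (not isolated)
Conditions: n-BuLi, THF, –30 °C; then 8, –78 to 0 °C
Reagents that add atoms: none
Why: Corey–Seebach umpolung; the dithiane anion opens the epoxide at its CH2 carbon (SN2), so the (R) carbinol centre (C4) is carried over unchanged.

Step 6
Reactants: 10 (2R)-1-(1,3-dithian-2-yl)propan-2-ol
Product: 11 tert-butyl{[(2R)-1-(1,3-dithian-2-yl)propan-2-yl]oxy}dimethylsilane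
Conditions: TBSCl, imidazole, DMF, rt
Reagents that add atoms: tert-butyldimethylsilyl chloride, CC(C)(C)[Si](C)(C)Cl
Why: Standard silyl protection of the secondary alcohol so that the dithiane can be lithiated again.

Step 7
Reactants: 11 tert-butyl{[(2R)-1-(1,3-dithian-2-yl)propan-2-yl]oxy}dimethylsilane; 12 propanal
Product: 14 1-{2-[(2R)-2-{[tert-butyl(dimethyl)silyl]oxy}propyl]-1,3-dithian-2-yl}propan-1-ol, via lithiated dithiane 13 (not isolated)
Conditions: t-BuLi, THF/HMPA (9:1), –78 °C; then 12, –78 °C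
Reagents that add atoms: none
Why: Second Corey–Seebach lithiation and 1,2-addition to the aldehyde; the new carbinol is an epimer mixture that is oxidised in the next step.

Step 8
Reactants: 14 1-{2-[(2R)-2-{[tert-butyl(dimethyl)silyl]oxy}propyl]-1,3-dithian-2-yl}propan-1-ol
Product: 15 1-{2-[(2R)-2-{[tert-butyl(dimethyl)silyl]oxy}propyl]-1,3-dithian-2-yl}propan-1-one
Conditions: Dess–Martin periodinane, CH2Cl2, 0 °C to rt
Reagents that add atoms: none
Why: Dess–Martin oxidation gives the 2-acyl-1,3-dithiane (an ethyl ketone enolisable on one side only) without touching sulfur or the silyl ether.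

**Acyl donor**

Step 9
Reactants: 16 (2S)-2-methylbutan-1-ol
Product: 17 (2S)-2-methylbutanoic acid
Conditions: TEMPO (cat.), NaOCl (cat.), NaClO2, MeCN/phosphate buffer (pH 6.7), 35 °C
Reagents that add atoms: sodium chlorite, [Na+].[O-]Cl=O
Why: TEMPO/chlorite oxidation of the primary alcohol to the acid under near-neutral conditions that do not epimerise the α-centre.

Step 10
Reactants: 17 (2S)-2-methylbutanoic acid (2 equiv)
Product: 18 (2S)-2-methylbutanoic anhydride
Conditions: DCC (0.5 equiv), CH2Cl2, 0 °C to rt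
Reagents that add atoms: none
Why: Carbodiimide dehydration to the symmetric anhydride, which acylates hindered alcohols without a ketene (racemising) pathway.

**Union and endgame**

Step 11
Reactants: 15 1-{2-[(2R)-2-{[tert-butyl(dimethyl)silyl]oxy}propyl]-1,3-dithian-2-yl}propan-1-one; 6 (2S,3R)-2-[(dimethylamino)methyl]-3-ethenyl-N,N-dimethyl-5-oxopentanamide
Product: 20 (2S,3R,5R,6S)-7-{2-[(2R)-2-{[tert-butyl(dimethyl)silyl]oxy}propyl]-1,3-dithian-2-yl}-2-[(dimethylamino)methyl]-3-ethenyl-5-hydroxy-N,N,6-trimethyl-7-oxoheptanamide, via enol borinate 19 (not isolated)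
Conditions: (–)-Ipc2BOTf, iPr2NEt, CH2Cl2, –78 to 0 °C; then 6, –78 to –20 °C; MeOH/pH 7 buffer
Reagents that add atoms: none
Why: Paterson boron aldol; the (Z)-enol borinate reacts through a chair transition state to give the 9,10-syn adduct, and the Ipc ligands select the aldehyde face that gives 9R,10S (C7 is too remote to interfere).

Step 12
Reactants: 20 (2S,3R,5R,6S)-7-{2-[(2R)-2-{[tert-butyl(dimethyl)silyl]oxy}propyl]-1,3-dithian-2-yl}-2-[(dimethylamino)methyl]-3-ethenyl-5-hydroxy-N,N,6-trimethyl-7-oxoheptanamide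
Product: 21 (2S,3R,5R,6S,7R)-7-{2-[(2R)-2-{[tert-butyl(dimethyl)silyl]oxy}propyl]-1,3-dithian-2-yl}-2-[(dimethylamino)methyl]-3-ethenyl-5,7-dihydroxy-N,N,6-trimethylnon-8-enamide
Conditions: CH2=CHMgBr (5 equiv), CH2Cl2/THF, –78 to –30 °C
Reagents that add atoms: vinylmagnesium bromide, C=C[Mg]Br
Why: Chelation-controlled Grignard 1,2-addition; the magnesium C9 alkoxide and the C1 carbonyl form a six-membered chelate and vinyl adds anti to the C10 methyl, which places the C1 oxygen anti to Me-10 as in the target.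

Step 13
Reactants: 21 (2S,3R,5R,6S,7R)-7-{2-[(2R)-2-{[tert-butyl(dimethyl)silyl]oxy}propyl]-1,3-dithian-2-yl}-2-[(dimethylamino)methyl]-3-ethenyl-5,7-dihydroxy-N,N,6-trimethylnon-8-enamide
Product: 22 (2S,3R,5R,6S,7R)-7-{2-[(2R)-2-{[tert-butyl(dimethyl)silyl]oxy}propyl]-1,3-dithian-2-yl}-2-[(dimethylamino)methyl]-3-ethenyl-N,N,6-trimethyl-5,7-bis[(triethylsilyl)oxy]non-8-enamide
Conditions: TESOTf, 2,6-lutidine, CH2Cl2, –78 to 0 °C
Reagents that add atoms: triethylsilyl triflate, CC[Si](CC)(CC)OS(=O)(=O)C(F)(F)F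
Why: Silyl triflate protection of both the secondary C9 and the hindered tertiary C1 hydroxyl, so that neither directs the later epoxidation or competes in the acylation.

Step 14
Reactants: 22 (2S,3R,5R,6S,7R)-7-{2-[(2R)-2-{[tert-butyl(dimethyl)silyl]oxy}propyl]-1,3-dithian-2-yl}-2-[(dimethylamino)methyl]-3-ethenyl-N,N,6-trimethyl-5,7-bis[(triethylsilyl)oxy]non-8-enamide
Product: 24 (3R,5R,6S,7R)-7-[(3R)-3-{[tert-butyl(dimethyl)silyl]oxy}butanoyl]-3-ethenyl-N,N,6-trimethyl-2-methylidene-5,7-bis[(triethylsilyl)oxy]non-8-enamide, via ammonium iodide 23 (not isolated)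
Conditions: MeI (excess), NaHCO3, MeCN/H2O (9:1), 40 °C; then DBU, CH2Cl2, 0 °C
Reagents that add atoms: water, O; iodomethane, CI (its methyl groups sit only in 23 and leave again)
Why: S-Methylation and hydrolysis unmask the dithiane to the C2 ketone while the amine is quaternised, and DBU then causes Hofmann-type (E1cB) elimination of trimethylamine to the acrylamide; both catalyst poisons and both mCPBA-sensitive groups are removed in one operation.

Step 15
Reactants: 24 (3R,5R,6S,7R)-7-[(3R)-3-{[tert-butyl(dimethyl)silyl]oxy}butanoyl]-3-ethenyl-N,N,6-trimethyl-2-methylidene-5,7-bis[(triethylsilyl)oxy]non-8-enamide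
Product: 25 2-{(1R,4R,5S,6R)-4-[(3R)-3-{[tert-butyl(dimethyl)silyl]oxy}butanoyl]-5-methyl-4,6-bis[(triethylsilyl)oxy]cyclohept-2-en-1-yl}-N,N-dimethylprop-2-enamide
Conditions: second-generation Grubbs catalyst (H2IMes)(PCy3)Cl2Ru=CHPh (10 mol %), toluene (2 mM), 80 °C
Reagents that add atoms: none
Why: Ring-closing metathesis of the two monosubstituted vinyl groups on C1 and C7 forms the cycloheptene (C5=C6); the 1,1-disubstituted, electron-poor acrylamide alkene is much slower to react.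

Step 16
Reactants: 25 2-{(1R,4R,5S,6R)-4-[(3R)-3-{[tert-butyl(dimethyl)silyl]oxy}butanoyl]-5-methyl-4,6-bis[(triethylsilyl)oxy]cyclohept-2-en-1-yl}-N,N-dimethylprop-2-enamide
Product: 27 (3aS,5R,6S,7S,8S,8aR)-7-[(3R)-3-{[tert-butyl(dimethyl)silyl]oxy}butanoyl]-8-hydroxy-6-methyl-3-methylidene-5,7-bis[(triethylsilyl)oxy]octahydro-2H-cyclohepta[b]furan-2-one, via epoxide 26 (not isolated)
Conditions: mCPBA, Na2HPO4, CH2Cl2, 0 °C to rt; then PPTS, wet CH2Cl2, rt
Reagents that add atoms: mCPBA, OOC(=O)c1cccc(Cl)c1; water, O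
Why: Prilezhaev epoxidation on the β face (anti to the allylic C1 silyl ether and to the C7 side chain), then 5-exo opening at C6 by the amide oxygen with inversion and hydrolysis of the iminium ether; this gives the cis-fused methylene lactone and the β C5 hydroxyl.

Step 17
Reactants: 27 (3aS,5R,6S,7S,8S,8aR)-7-[(3R)-3-{[tert-butyl(dimethyl)silyl]oxy}butanoyl]-8-hydroxy-6-methyl-3-methylidene-5,7-bis[(triethylsilyl)oxy]octahydro-2H-cyclohepta[b]furan-2-one; 18 (2S)-2-methylbutanoic anhydride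
Product: 28 (3aS,5R,6S,7S,8S,8aR)-7-[(3R)-3-{[tert-butyl(dimethyl)silyl]oxy}butanoyl]-6-methyl-3-methylidene-2-oxo-5,7-bis[(triethylsilyl)oxy]octahydro-2H-cyclohepta[b]furan-8-yl (2S)-2-methylbutanoate
Conditions: 18 (3 equiv), DMAP, pyridine, CH2Cl2, rt
Reagents that add atoms: none
Why: DMAP-catalysed acylation (Steglich type) of the only free hydroxyl (C5); the anhydride transfers the acyl group with its (S) centre intact.

Step 18
Reactants: 28 (3aS,5R,6S,7S,8S,8aR)-7-[(3R)-3-{[tert-butyl(dimethyl)silyl]oxy}butanoyl]-6-methyl-3-methylidene-2-oxo-5,7-bis[(triethylsilyl)oxy]octahydro-2H-cyclohepta[b]furan-8-yl (2S)-2-methylbutanoate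
Product: 29 (3aS,5R,6S,7S,8S,8aR)-5,7-dihydroxy-7-[(3R)-3-hydroxybutanoyl]-6-methyl-3-methylidene-2-oxooctahydro-2H-cyclohepta[b]furan-8-yl (2S)-2-methylbutanoate
Conditions: HF·pyridine, pyridine, THF, 0 °C to rt
Reagents that add atoms: none
Why: Fluoride-mediated global desilylation, buffered with pyridine, removes all three silyl ethers without affecting the methylene lactone, the ester or the β-hydroxy ketone.

**Compound list**

1 | 5,6-dihydro-2H-pyran-2-one | O=C1C=CCCO1 | starting material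
2 | (4S)-4-ethenyloxan-2-one | C=C[C@H]1CCOC(=O)C1 | intermediate
3 | lithium enolate of 2 | C=C[C@H]1CCOC(O[Li])=C1 | intermediate (not isolated)
4 | (3S,4R)-3-[(dimethylamino)methyl]-4-ethenyloxan-2-one (3,4-trans) | C=C[C@H]1CCOC(=O)[C@@H]1CN(C)C | intermediate
5 | (2S,3R)-2-[(dimethylamino)methyl]-3-ethenyl-5-hydroxy-N,N-dimethylpentanamide | CN(C)C[C@@H](C(=O)N(C)C)[C@@H](C=C)CCO | intermediate
6 | (2S,3R)-2-[(dimethylamino)methyl]-3-ethenyl-N,N-dimethyl-5-oxopentanamide (fragment A) | CN(C)C[C@@H](C(=O)N(C)C)[C@@H](C=C)CC=O | intermediate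
7 | 1,3-dithiane | C1CSCSC1 | starting material
8 | (2R)-2-methyloxirane | C[C@@H]1CO1 | starting material
9 | 2-lithio-1,3-dithiane | [Li]C1SCCCS1 | intermediate (not isolated)
10 | (2R)-1-(1,3-dithian-2-yl)propan-2-ol | C[C@@H](O)CC1SCCCS1 | intermediate
11 | tert-butyl{[(2R)-1-(1,3-dithian-2-yl)propan-2-yl]oxy}dimethylsilane | C[C@@H](O[Si](C)(C)C(C)(C)C)CC1SCCCS1 | intermediate
12 | propanal | CCC=O | starting material
13 | 2-lithio derivative of 11 | C[C@@H](O[Si](C)(C)C(C)(C)C)CC1([Li])SCCCS1 | intermediate (not isolated)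
14 | 1-{2-[(2R)-2-{[tert-butyl(dimethyl)silyl]oxy}propyl]-1,3-dithian-2-yl}propan-1-ol (both carbinol epimers) | CCC(O)C1(C[C@@H](C)O[Si](C)(C)C(C)(C)C)SCCCS1 | intermediate
15 | 1-{2-[(2R)-2-{[tert-butyl(dimethyl)silyl]oxy}propyl]-1,3-dithian-2-yl}propan-1-one (fragment B) | CCC(=O)C1(C[C@@H](C)O[Si](C)(C)C(C)(C)C)SCCCS1 | intermediate
16 | (2S)-2-methylbutan-1-ol | CC[C@H](C)CO | starting material
17 | (2S)-2-methylbutanoic acid | CC[C@H](C)C(=O)O | intermediate
18 | (2S)-2-methylbutanoic anhydride | CC[C@H](C)C(=O)OC(=O)[C@@H](C)CC | intermediate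
19 | (Z)-enol diisopinocampheylborinate of 15 (Ipc groups from (+)-α-pinene, drawn without their stereodescriptors) | C/C=C(\OB(C1CC2CC(C1C)C2(C)C)C1CC2CC(C1C)C2(C)C)C1(C[C@@H](C)O[Si](C)(C)C(C)(C)C)SCCCS1 | intermediate (not isolated)
20 | (2S,3R,5R,6S)-7-{2-[(2R)-2-{[tert-butyl(dimethyl)silyl]oxy}propyl]-1,3-dithian-2-yl}-2-[(dimethylamino)methyl]-3-ethenyl-5-hydroxy-N,N,6-trimethyl-7-oxoheptanamide | CN(C)C[C@@H](C(=O)N(C)C)[C@@H](C=C)C[C@@H](O)[C@H](C)C(=O)C1(C[C@@H](C)O[Si](C)(C)C(C)(C)C)SCCCS1 | intermediate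
21 | (2S,3R,5R,6S,7R)-7-{2-[(2R)-2-{[tert-butyl(dimethyl)silyl]oxy}propyl]-1,3-dithian-2-yl}-2-[(dimethylamino)methyl]-3-ethenyl-5,7-dihydroxy-N,N,6-trimethylnon-8-enamide | CN(C)C[C@@H](C(=O)N(C)C)[C@@H](C=C)C[C@@H](O)[C@H](C)[C@](O)(C=C)C1(C[C@@H](C)O[Si](C)(C)C(C)(C)C)SCCCS1 | intermediate
22 | 5,7-bis(triethylsilyl) ether of 21 | CN(C)C[C@@H](C(=O)N(C)C)[C@@H](C=C)C[C@@H](O[Si](CC)(CC)CC)[C@H](C)[C@](O[Si](CC)(CC)CC)(C=C)C1(C[C@@H](C)O[Si](C)(C)C(C)(C)C)SCCCS1 | intermediate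
23 | trimethylammonium iodide of the C2 ketone (dithiane removed, amine quaternised) | C[N+](C)(C)C[C@@H](C(=O)N(C)C)[C@@H](C=C)C[C@@H](O[Si](CC)(CC)CC)[C@H](C)[C@](O[Si](CC)(CC)CC)(C=C)C(=O)C[C@@H](C)O[Si](C)(C)C(C)(C)C.[I-] | intermediate (not isolated)
24 | (3R,5R,6S,7R)-7-[(3R)-3-{[tert-butyl(dimethyl)silyl]oxy}butanoyl]-3-ethenyl-N,N,6-trimethyl-2-methylidene-5,7-bis[(triethylsilyl)oxy]non-8-enamide | C=C(C(=O)N(C)C)[C@@H](C=C)C[C@@H](O[Si](CC)(CC)CC)[C@H](C)[C@](O[Si](CC)(CC)CC)(C=C)C(=O)C[C@@H](C)O[Si](C)(C)C(C)(C)C | intermediate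
25 | 2-{(1R,4R,5S,6R)-4-[(3R)-3-{[tert-butyl(dimethyl)silyl]oxy}butanoyl]-5-methyl-4,6-bis[(triethylsilyl)oxy]cyclohept-2-en-1-yl}-N,N-dimethylprop-2-enamide | C=C(C(=O)N(C)C)[C@H]1C=C[C@](O[Si](CC)(CC)CC)(C(=O)C[C@@H](C)O[Si](C)(C)C(C)(C)C)[C@@H](C)[C@H](O[Si](CC)(CC)CC)C1 | intermediate
26 | β-epoxide of 25 (C5–C6 oxirane cis to the C9 oxygen; 1S,5S,6S,7S by skeleton locants) | C=C(C(=O)N(C)C)[C@H]1[C@@H]2O[C@@H]2[C@](O[Si](CC)(CC)CC)(C(=O)C[C@@H](C)O[Si](C)(C)C(C)(C)C)[C@@H](C)[C@H](O[Si](CC)(CC)CC)C1 | intermediate (not isolated)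
27 | (3aS,5R,6S,7S,8S,8aR)-7-[(3R)-3-{[tert-butyl(dimethyl)silyl]oxy}butanoyl]-8-hydroxy-6-methyl-3-methylidene-5,7-bis[(triethylsilyl)oxy]octahydro-2H-cyclohepta[b]furan-2-one | C=C1C(=O)O[C@@H]2[C@H]1C[C@@H](O[Si](CC)(CC)CC)[C@H](C)[C@@](O[Si](CC)(CC)CC)(C(=O)C[C@@H](C)O[Si](C)(C)C(C)(C)C)[C@H]2O | intermediate
28 | (2S)-2-methylbutanoate of 27 | C=C1C(=O)O[C@@H]2[C@H]1C[C@@H](O[Si](CC)(CC)CC)[C@H](C)[C@@](O[Si](CC)(CC)CC)(C(=O)C[C@@H](C)O[Si](C)(C)C(C)(C)C)[C@H]2OC(=O)[C@@H](C)CC | intermediate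
29 | (3aS,5R,6S,7S,8S,8aR)-5,7-dihydroxy-7-[(3R)-3-hydroxybutanoyl]-6-methyl-3-methylidene-2-oxooctahydro-2H-cyclohepta[b]furan-8-yl (2S)-2-methylbutanoate | C=C1C(=O)O[C@@H]2[C@H]1C[C@@H](O)[C@H](C)[C@@](O)(C(=O)C[C@@H](C)O)[C@H]2OC(=O)[C@@H](C)CC | target

**Step count**

Total: 18 steps. Longest linear sequence: 12 steps (1–4, then 11–18; the branch 5–8, then 11–18, is equally long). Steps 9–10 form a third branch that joins at step 17.

**Steps most likely to fail, with fallbacks**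

Step 11. The aldol depends on reagent control with a hindered acyl dithiane ketone, and the facial sense of the (–)-Ipc reagent is assigned by analogy only; the (+)-reagent is the first thing to try if the other syn pair forms. The fallback sets out from 6 and comes back at 20. An Evans aldol of 6 with (4S)-4-benzyl-3-propanoyl-1,3-oxazolidin-2-one (Bu2BOTf, iPr2NEt, CH2Cl2, –78 °C) gives the syn-aldol imide F1 with auxiliary-controlled 9R,10S. Transamination with MeNHOMe·HCl/AlMe3 gives the Weinreb amide F2. Excess lithiated dithiane 13 (from 11) then acylates at C1 to give 20.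

Step 12. The ketone is flanked by a quaternary dithiane carbon, and the C1 configuration depends on chelation beating Felkin control. The fallback sets out from 6 and comes back at 22, reversing the order in which the two C1 substituents arrive. A boron aldol of 6 with pent-1-en-3-one under the conditions of step 11 gives the hydroxy enone F3, and TESOTf/2,6-lutidine gives the silyl ether F4. Lithiated dithiane 13 (generated with n-BuLi in THF without HMPA) adds 1,2 to the enone under Felkin–Anh control to give the tertiary alcohol F5; with the dithiane as the nucleophile, Felkin control leads to the same C1 configuration. TESOTf then gives 22.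

Step 16. Epoxidation may occur on the α face, or Baeyer–Villiger oxidation of the C2 ketone may compete. The fallback sets out from 25 and comes back at 27, replacing steric control by a directing group. PPTS in MeOH at 0 °C removes only the secondary C9 silyl ether to give the alcohol F6. VO(acac)2/t-BuOOH, directed across the ring by the β C9 hydroxyl, gives the β-epoxide F7. PPTS in wet CH2Cl2 closes the lactone to the diol F8. TESCl/imidazole at –20 °C silylates the less hindered C9 hydroxyl to give 27.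

**Further compounds**

F1 | step 11 | (2S,3R,5R,6S)-7-[(4S)-4-benzyl-2-oxo-1,3-oxazolidin-3-yl]-2-[(dimethylamino)methyl]-3-ethenyl-5-hydroxy-N,N,6-trimethyl-7-oxoheptanamide | CN(C)C[C@@H](C(=O)N(C)C)[C@@H](C=C)C[C@@H](O)[C@H](C)C(=O)N1[C@@H](Cc2ccccc2)COC1=O
F2 | step 11 | (2S,3R,5R,6S)-2-[(dimethylamino)methyl]-3-ethenyl-5-hydroxy-N7-methoxy-N1,N1,N7,6-tetramethylheptanediamide | CN(C)C[C@@H](C(=O)N(C)C)[C@@H](C=C)C[C@@H](O)[C@H](C)C(=O)N(C)OC
F3 | step 12 | (2S,3R,5R,6S)-2-[(dimethylamino)methyl]-3-ethenyl-5-hydroxy-N,N,6-trimethyl-7-oxonon-8-enamide | CN(C)C[C@@H](C(=O)N(C)C)[C@@H](C=C)C[C@@H](O)[C@H](C)C(=O)C=C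
F4 | step 12 | (2S,3R,5R,6S)-2-[(dimethylamino)methyl]-3-ethenyl-N,N,6-trimethyl-7-oxo-5-[(triethylsilyl)oxy]non-8-enamide | CN(C)C[C@@H](C(=O)N(C)C)[C@@H](C=C)C[C@@H](O[Si](CC)(CC)CC)[C@H](C)C(=O)C=C
F5 | step 12 | (2S,3R,5R,6S,7R)-7-{2-[(2R)-2-{[tert-butyl(dimethyl)silyl]oxy}propyl]-1,3-dithian-2-yl}-2-[(dimethylamino)methyl]-3-ethenyl-7-hydroxy-N,N,6-trimethyl-5-[(triethylsilyl)oxy]non-8-enamide | CN(C)C[C@@H](C(=O)N(C)C)[C@@H](C=C)C[C@@H](O[Si](CC)(CC)CC)[C@H](C)[C@](O)(C=C)C1(C[C@@H](C)O[Si](C)(C)C(C)(C)C)SCCCS1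
F6 | step 16 | 2-{(1R,4R,5S,6R)-4-[(3R)-3-{[tert-butyl(dimethyl)silyl]oxy}butanoyl]-6-hydroxy-5-methyl-4-[(triethylsilyl)oxy]cyclohept-2-en-1-yl}-N,N-dimethylprop-2-enamide | C=C(C(=O)N(C)C)[C@H]1C=C[C@](O[Si](CC)(CC)CC)(C(=O)C[C@@H](C)O[Si](C)(C)C(C)(C)C)[C@@H](C)[C@H](O)C1
F7 | step 16 | β-epoxide of F6 (C5–C6 oxirane cis to the C9 hydroxyl) | C=C(C(=O)N(C)C)[C@H]1[C@@H]2O[C@@H]2[C@](O[Si](CC)(CC)CC)(C(=O)C[C@@H](C)O[Si](C)(C)C(C)(C)C)[C@@H](C)[C@H](O)C1
F8 | step 16 | (3aS,5R,6S,7S,8S,8aR)-7-[(3R)-3-{[tert-butyl(dimethyl)silyl]oxy}butanoyl]-5,8-dihydroxy-6-methyl-3-methylidene-7-[(triethylsilyl)oxy]octahydro-2H-cyclohepta[b]furan-2-one | C=C1C(=O)O[C@@H]2[C@H]1C[C@@H](O)[C@H](C)[C@@](O[Si](CC)(CC)CC)(C(=O)C[C@@H](C)O[Si](C)(C)C(C)(C)C)[C@H]2O
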